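| flask | substrate | enzyme | remark |
|---|---|---|---|
| autumn | 0.17 M | 0.02 mol% | run made earlier |
| midnight | 0.26 M | 0.02 mol% | run made earlier |
| flask | 0.12 M | 0.02 mol% |  |

| run | time / h | target / % | substrate / % |
|---|---|---|---|
| autumn | 0.833 | 13.2 | 85.0 |
| autumn | 2.50 | 29.4 | 68.7 |
| autumn | 4.00 | 38.9 | 62.2 |
| autumn | 6.00 | 45.2 | 53.0 |
| midnight | 1.50 | 26.6 | 71.8 |
| midnight | 3.00 | 41.3 | 57.8 |
| midnight | 5.00 | 53.7 | 45.6 |
| midnight | 6.00 | 57.2 | 40.0 |

(standard deviation of a reading: 1 percentage point)

* factor on the rate of making target when 30% of the substrate are converted if enzyme is charged twice over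
* factor on the rate when 30% of the substrate are converted if enzyme is charged at 0.1 mol% instead

- on the list of suspects stand: substrate + enzyme -> target + enzyme; enzyme <-> dormant form; substrate -> uncatalysed product

The slowing of the autumn run is what I read first: its substrate decays with an apparent first-order constant of 0.195 h⁻¹ up to 0.833 h, but of 0.0800 h⁻¹ from 4.00 h to 6.00 h, which I take as enzyme relaxing into its dormant form, an off-cycle form of the catalyst. Dividing the first by the second removes the clock and leaves 2.44, the early-to-late ratio: a reading, with the scatter of its substrate values, of how far the apparent constant falls between two windows that also differ in substrate and that each average over a changing enzyme.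

At 30% conversion the substrate is equal in every variant of this flask, so the rate there goes with the charge times the active share on arrival. Taking this ratio as my rough estimate of the fall in active share, and supposing that the flask arrives as in the late window and the 0.1 mol% variant as in the early one, my factor is 12.2; doubling arrives in between, so I can only bracket it from 2 to 4.88. The midnight run reads 1.80, lower than autumn, so one number is only a reading. The forecast gives 3.4 and 12, since the faster flasks arrive “with more enzyme still active”.

The flask gives 3.07 for doubling and 12.3 for 0.1 mol%, from these steps:

    substrate + enzyme → target + enzyme, rate k1*[substrate]^2.5*[enzyme]/(1 + ([substrate]/Kh1)^2.5) (0.110 M, k = 3.90 × 10⁵ M⁻²·⁵ h⁻¹)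
    enzyme ⇌ dormant form (K = 2.50, k = 0.630 h⁻¹)
    substrate → uncatalysed product (k = 0.00610 h⁻¹)

It reaches 30% conversion at 4.27 h, and at 4.00 h its enzyme stands at 30.7% of the charge. Divided by its charge factor, the 0.1 mol% answer leaves 2.47, against the ratio of 2.44, while doubling leaves 1.53, lower than that ratio.

The runs were computed with constants of no real substance; the scatter is artificial.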